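**Strategy**

Each end group (ring A, C1–C6 in carotenoid numbering) is traced back to 2,4,4-trimethylcyclohex-2-enone. The key step, a Robinson annulation of isobutyraldehyde with ethyl vinyl ketone, closes ring A in one operation: Michael addition makes the quaternary C1–C2 bond and aldol condensation the C5–C6 bond. It exploits the allylic array C4=C5(CH3)–C6H beside the gem-dimethyl carbon C1, which is the reductively 1,3-transposed form of the enone unit C4(=O)–C5(CH3)=C6H. CBS reduction and an anti-SN2′ alkenylation then move the double bond to C4=C5 and set (R)-C6 with the C7–C11 chain attached. Two C15 phosphonium salts and the C10 dialdehyde complete the C2-symmetric polyene in a two-directional Wittig reaction.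

Key step: step 1

Numbering: carotenoid numbering is used. C1 is the gem-dimethyl ring carbon, C2 and C3 the ring CH2 groups, C4 the ring CH=, C5 the methyl-bearing ring carbon, C6 the stereocentre, C7–C15 the chain; primed numbers denote the second half.

Assumption: (E)-3-methylpent-2-en-4-yn-1-ol (8) and (2E,4E,6E)-2,7-dimethylocta-2,4,6-trienedial (17) are taken as purchasable intermediates of industrial vitamin A and carotenoid manufacture.

**Route**

Step 1
Reactants: 1 isobutyraldehyde (2-methylpropanal); 2 ethyl vinyl ketone (pent-1-en-3-one)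
Product: 5 2,4,4-trimethylcyclohex-2-en-1-one, via keto aldehyde 3 (not isolated), via ketol 4 (not isolated)
Conditions: H2SO4 (cat.), toluene, 45 °C, then reflux with Dean–Stark trap
Reagents that add atoms: none
Why: Acid-catalysed Robinson annulation: the enol of 1 adds to protonated 2 (Michael addition) and creates the quaternary carbon C1 with the C1–C2 bond, giving keto aldehyde 3; the ethyl-ketone enol of 3 then attacks the aldehyde carbon (future C6) through its CH2 carbon (future C5), and dehydration of ketol 4 gives the conjugated enone, so that C5–C6 is forged as the enone double bond whose sigma bond persists to the target. The closest known reaction type is the acid-catalysed annulation of α-branched aldehydes with alkyl vinyl ketones to 4,4-disubstituted cyclohex-2-enones. Ring A is closed in the aldol step in a 6-(enolendo)-exo-trig mode. No stereocentre is formed (5 is achiral); C6 is set later by steps 2 and 6. The step needs chemoselectivity between the two carbonyl partners, which is secured because 1 has a single α-hydrogen (it can act only once as Michael donor and cannot form an enal by self-condensation) and because only the ethyl-side α-carbon of the ketone in 3 can reach the aldehyde through a six-membered transition state (the other α-carbon would close a four-membered ring).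

Step 2
Reactants: 5 2,4,4-trimethylcyclohex-2-en-1-one
Product: 6 (R)-2,4,4-trimethylcyclohex-2-en-1-ol
Conditions: (S)-1-methyl-3,3-diphenyltetrahydro-1H,3H-pyrrolo[1,2-c][1,3,2]oxazaborole (10 mol %), BH3·SMe2, THF, −20 °C; MeOH quench
Reagents that add atoms: none
Why: CBS reduction, 1,2-selective on the enone; the methyl-bearing alkene branch acts as the large group, so the (S)-oxazaborolidine should deliver hydride to the face that gives the (R)-carbinol at C4.

Step 3
Reactants: 6 (R)-2,4,4-trimethylcyclohex-2-en-1-ol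
Product: 7 (R)-2,4,4-trimethylcyclohex-2-en-1-yl pyridine-2-carboxylate
Conditions: picolinic acid, N,N'-dicyclohexylcarbodiimide, 4-(dimethylamino)pyridine (cat.), CH2Cl2, 0 °C to rt
Reagents that add atoms: picolinic acid, OC(=O)c1ccccn1
Why: Steglich esterification acylates the secondary allylic alcohol at oxygen, so the C4 configuration is retained, and installs a chelating leaving group for step 6.

Step 4
Reactants: 8 (E)-3-methylpent-2-en-4-yn-1-ol
Product: 9 tert-butyldimethyl{[(E)-3-methylpent-2-en-4-yn-1-yl]oxy}silane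
Conditions: TBSCl, imidazole, CH2Cl2, 0 °C to rt
Reagents that add atoms: tert-butyldimethylsilyl chloride, CC(C)(C)[Si](C)(C)Cl
Why: Silyl ether protection of the primary allylic alcohol masks the acidic OH before the organometallic steps; the alkene geometry is untouched.

Step 5
Reactants: 9 tert-butyldimethyl{[(E)-3-methylpent-2-en-4-yn-1-yl]oxy}silane
Product: 11 tert-butyl{[(2E,4E)-5-iodo-3-methylpenta-2,4-dien-1-yl]oxy}dimethylsilane, via alkenylzirconocene 10 (not isolated)
Conditions: Cp2Zr(H)Cl, THF, rt, dark; then I2, 0 °C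
Reagents that add atoms: iodine, II
Why: Hydrozirconation adds Zr–H syn across the terminal alkyne with zirconium at the terminal carbon, and iodinolysis proceeds with retention, so the new C7=C8 bond should be E; the trisubstituted alkene is far less reactive than the alkyne.

Step 6
Reactants: 7 (R)-2,4,4-trimethylcyclohex-2-en-1-yl pyridine-2-carboxylate; 11 tert-butyl{[(2E,4E)-5-iodo-3-methylpenta-2,4-dien-1-yl]oxy}dimethylsilane
Product: 14 tert-butyldimethyl{[(2E,4E)-3-methyl-5-[(1R)-2,6,6-trimethylcyclohex-2-en-1-yl]penta-2,4-dien-1-yl]oxy}silane, via dienyllithium 12 (not isolated), via dienylmagnesium bromide 13 (not isolated)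
Conditions: 11 (1.5 equiv), t-BuLi (2 equiv per 11), Et2O, −78 °C; MgBr2·OEt2; CuBr·SMe2 (20 mol %); then 7, THF, −40 to 0 °C
Reagents that add atoms: none
Why: Copper-catalysed anti-SN2′ allylic substitution of an allylic picolinate with an alkenyl Grignard reagent: magnesium chelation by the pyridyl ester activates the leaving group, monovalent copper adds at C6 on the face opposite to the C4–O bond, and reductive elimination from the trivalent σ-allylcopper delivers the dienyl group there, so (R)-C4–O is translated into (R)-C6 while the ring double bond moves to C4=C5.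

Step 7
Reactants: 14 tert-butyldimethyl{[(2E,4E)-3-methyl-5-[(1R)-2,6,6-trimethylcyclohex-2-en-1-yl]penta-2,4-dien-1-yl]oxy}silane
Product: 16 [(2E,4E)-3-methyl-5-[(1R)-2,6,6-trimethylcyclohex-2-en-1-yl]penta-2,4-dien-1-yl]triphenylphosphonium bromide, via dienol 15 (not isolated)
Conditions: PPh3·HBr, MeOH, rt
Reagents that add atoms: triphenylphosphine hydrobromide, [PH+](c1ccccc1)(c1ccccc1)c1ccccc1.[Br-]
Why: Acidic methanolysis removes the silyl ether, and the allylic alcohol 15 ionises to a pentadienyl cation that triphenylphosphine traps at the primary terminus C11 (allylic phosphonium salt formation); C6 is not part of the cation and should keep its configuration.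

Step 8
Reactants: 16 [(2E,4E)-3-methyl-5-[(1R)-2,6,6-trimethylcyclohex-2-en-1-yl]penta-2,4-dien-1-yl]triphenylphosphonium bromide (2.2 equiv); 17 (2E,4E,6E)-2,7-dimethylocta-2,4,6-trienedial
Product: 20 (6R,6'R)-ε,ε-carotene, via ylide 18 (not isolated), via apo-aldehyde 19 (not isolated)
Conditions: NaOMe, MeOH/CH2Cl2, 0 °C to rt; then reflux in heptane (Z to E equilibration), crystallisation
Reagents that add atoms: none
Why: Two-directional double Wittig olefination of the symmetric dialdehyde forms C11=C12 and C11'=C12'; the semi-stabilised allylic ylide should give E/Z mixtures at these bonds, which thermal equilibration converts into the all-E polyene, and the two C6 stereocentres are not touched.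

**Compound list**

1 | isobutyraldehyde (2-methylpropanal) | CC(C)C=O | starting material
2 | ethyl vinyl ketone (pent-1-en-3-one) | CCC(=O)C=C | starting material
3 | 2,2-dimethyl-5-oxoheptanal (keto aldehyde) | CCC(=O)CCC(C)(C)C=O | intermediate
4 | 3-hydroxy-2,4,4-trimethylcyclohexan-1-one (ketol, mixture of diastereomers) | CC1C(O)C(C)(C)CCC1=O | intermediate
5 | 2,4,4-trimethylcyclohex-2-en-1-one | CC1=CC(C)(C)CCC1=O | intermediate
6 | (R)-2,4,4-trimethylcyclohex-2-en-1-ol | O[C@@H]1CCC(C)(C)C=C1C | intermediate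
7 | (R)-2,4,4-trimethylcyclohex-2-en-1-yl pyridine-2-carboxylate | O=C(O[C@@H]1CCC(C)(C)C=C1C)c1ccccn1 | intermediate
8 | (E)-3-methylpent-2-en-4-yn-1-ol | C#C/C(C)=C/CO | starting material
9 | tert-butyldimethyl{[(E)-3-methylpent-2-en-4-yn-1-yl]oxy}silane | C#C/C(C)=C/CO[Si](C)(C)C(C)(C)C | intermediate
10 | chlorobis(cyclopentadienyl)[(1E,3E)-5-(tert-butyldimethylsilyloxy)-3-methylpenta-1,3-dien-1-yl]zirconium (cyclopentadienyl rings drawn σ-bonded) | Cl[Zr](/C=C/C(C)=C/CO[Si](C)(C)C(C)(C)C)(C1C=CC=C1)C1C=CC=C1 | intermediate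
11 | tert-butyl{[(2E,4E)-5-iodo-3-methylpenta-2,4-dien-1-yl]oxy}dimethylsilane | I/C=C/C(C)=C/CO[Si](C)(C)C(C)(C)C | intermediate
12 | [(1E,3E)-5-(tert-butyldimethylsilyloxy)-3-methylpenta-1,3-dien-1-yl]lithium | [Li]/C=C/C(C)=C/CO[Si](C)(C)C(C)(C)C | intermediate
13 | [(1E,3E)-5-(tert-butyldimethylsilyloxy)-3-methylpenta-1,3-dien-1-yl]magnesium bromide | Br[Mg]/C=C/C(C)=C/CO[Si](C)(C)C(C)(C)C | intermediate
14 | tert-butyldimethyl{[(2E,4E)-3-methyl-5-[(1R)-2,6,6-trimethylcyclohex-2-en-1-yl]penta-2,4-dien-1-yl]oxy}silane | CC1=CCCC(C)(C)[C@H]1/C=C/C(C)=C/CO[Si](C)(C)C(C)(C)C | intermediate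
15 | (2E,4E)-3-methyl-5-[(1R)-2,6,6-trimethylcyclohex-2-en-1-yl]penta-2,4-dien-1-ol | CC1=CCCC(C)(C)[C@H]1/C=C/C(C)=C/CO | intermediate
16 | [(2E,4E)-3-methyl-5-[(1R)-2,6,6-trimethylcyclohex-2-en-1-yl]penta-2,4-dien-1-yl]triphenylphosphonium bromide | CC1=CCCC(C)(C)[C@H]1/C=C/C(C)=C/C[P+](c1ccccc1)(c1ccccc1)c1ccccc1.[Br-] | intermediate
17 | (2E,4E,6E)-2,7-dimethylocta-2,4,6-trienedial | O=C/C(C)=C/C=C/C=C(C)/C=O | starting material
18 | {(2E,4E)-3-methyl-5-[(1R)-2,6,6-trimethylcyclohex-2-en-1-yl]penta-2,4-dien-1-ylidene}triphenylphosphorane (ylide) | CC1=CCCC(C)(C)[C@H]1/C=C/C(C)=C/C=P(c1ccccc1)(c1ccccc1)c1ccccc1 | intermediate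
19 | (2E,4E,6E,8E,10E,12E)-2,7,11-trimethyl-13-[(1R)-2,6,6-trimethylcyclohex-2-en-1-yl]trideca-2,4,6,8,10,12-hexaenal (12'-apo-ε-caroten-12'-al) | CC1=CCCC(C)(C)[C@H]1/C=C/C(C)=C/C=C/C(C)=C/C=C/C=C(C)/C=O | intermediate
20 | (6R,6'R)-ε,ε-carotene | CC1=CCCC(C)(C)[C@H]1/C=C/C(C)=C/C=C/C(C)=C/C=C/C=C(C)/C=C/C=C(C)/C=C/[C@H]1C(C)=CCCC1(C)C | target

**Step count**

Total step count: 8. Longest linear sequence: 6 steps (steps 1, 2, 3, 6, 7, 8).

**Steps most likely to fail**

Step 6. The dienylcopper may attack the carbinol carbon C4 (direct substitution) instead of the neopentylic C6, or the anti course may be partly lost. The fallback replaces the intermolecular substitution by a suprafacial sigmatropic shift; it sets out from 5 and comes back at 15. Reduction of 5 with the enantiomeric (R)-oxazaborolidine and BH3·SMe2 should give (S)-2,4,4-trimethylcyclohex-2-en-1-ol F1. O-Alkylation with KH and Bu3SnCH2I gives tributyl({[(1S)-2,4,4-trimethylcyclohex-2-en-1-yl]oxy}methyl)stannane F2. Tin–lithium exchange with n-BuLi in THF at −78 °C generates ({[(1S)-2,4,4-trimethylcyclohex-2-en-1-yl]oxy}methyl)lithium F3, which undergoes the [2,3]-Wittig–Still rearrangement on the face of the C4–O bond to give [(1R)-2,6,6-trimethylcyclohex-2-en-1-yl]methanol F4, with the double bond at C4=C5. Dess–Martin oxidation gives (1R)-2,6,6-trimethylcyclohex-2-ene-1-carbaldehyde F5. Horner–Wadsworth–Emmons olefination with the anion of triethyl 3-methyl-4-phosphonocrotonate (LiN(SiMe3)2, THF, −78 °C) gives ethyl (2E,4E)-3-methyl-5-[(1R)-2,6,6-trimethylcyclohex-2-en-1-yl]penta-2,4-dienoate F6. Reduction with i-Bu2AlH in CH2Cl2 at −78 °C gives 15, which is converted into 16 under the conditions of step 7.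

Step 7. Under HBr the ring double bond may migrate from C4=C5 into conjugation, the pentadienyl cation may lose the proton at C6, and C9=C10 may scramble. The fallback avoids the cation; it sets out from 14 and comes back at 16. Desilylation with Bu4NF in THF gives 15, now isolated. Appel bromination (CBr4, PPh3, 2,6-lutidine, CH2Cl2, −20 °C) gives (6R)-6-[(1E,3E)-5-bromo-3-methylpenta-1,3-dien-1-yl]-1,5,5-trimethylcyclohex-1-ene F7. Displacement with PPh3 in ethyl acetate at rt precipitates 16.

Step 8. The second olefination may stay incomplete and the two new double bonds may form with low E selectivity that thermal equilibration does not fully correct. The fallback changes the olefination type; it sets out from 14 and comes back at 20. Desilylation with Bu4NF gives 15. Mitsunobu reaction with 1-phenyl-1H-tetrazole-5-thiol (PPh3, diisopropyl azodicarboxylate, THF) gives 5-{[(2E,4E)-3-methyl-5-[(1R)-2,6,6-trimethylcyclohex-2-en-1-yl]penta-2,4-dien-1-yl]sulfanyl}-1-phenyl-1H-tetrazole F8. Oxidation with H2O2 and (NH4)6Mo7O24·4H2O in ethanol gives the sulfone 5-{[(2E,4E)-3-methyl-5-[(1R)-2,6,6-trimethylcyclohex-2-en-1-yl]penta-2,4-dien-1-yl]sulfonyl}-1-phenyl-1H-tetrazole F9. Double Julia–Kocienski olefination of 17 with the anion of F9 (KN(SiMe3)2, THF, −78 °C to rt) passes through 19 and, after iodine-catalysed equilibration, should give 20.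

**Further compounds**

F1 | step 6 | (S)-2,4,4-trimethylcyclohex-2-en-1-ol | O[C@H]1CCC(C)(C)C=C1C
F2 | step 6 | tributyl({[(1S)-2,4,4-trimethylcyclohex-2-en-1-yl]oxy}methyl)stannane | CCCC[Sn](CCCC)(CCCC)CO[C@H]1CCC(C)(C)C=C1C
F3 | step 6 | ({[(1S)-2,4,4-trimethylcyclohex-2-en-1-yl]oxy}methyl)lithium | [Li]CO[C@H]1CCC(C)(C)C=C1C
F4 | step 6 | [(1R)-2,6,6-trimethylcyclohex-2-en-1-yl]methanol | CC1=CCCC(C)(C)[C@H]1CO
F5 | step 6 | (1R)-2,6,6-trimethylcyclohex-2-ene-1-carbaldehyde | CC1=CCCC(C)(C)[C@H]1C=O
F6 | step 6 | ethyl (2E,4E)-3-methyl-5-[(1R)-2,6,6-trimethylcyclohex-2-en-1-yl]penta-2,4-dienoate | CC1=CCCC(C)(C)[C@H]1/C=C/C(C)=C/C(=O)OCC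
F7 | step 7 | (6R)-6-[(1E,3E)-5-bromo-3-methylpenta-1,3-dien-1-yl]-1,5,5-trimethylcyclohex-1-ene | CC1=CCCC(C)(C)[C@H]1/C=C/C(C)=C/CBr
F8 | step 8 | 5-{[(2E,4E)-3-methyl-5-[(1R)-2,6,6-trimethylcyclohex-2-en-1-yl]penta-2,4-dien-1-yl]sulfanyl}-1-phenyl-1H-tetrazole | CC1=CCCC(C)(C)[C@H]1/C=C/C(C)=C/CSc1nnnn1-c1ccccc1
F9 | step 8 | 5-{[(2E,4E)-3-methyl-5-[(1R)-2,6,6-trimethylcyclohex-2-en-1-yl]penta-2,4-dien-1-yl]sulfonyl}-1-phenyl-1H-tetrazole | CC1=CCCC(C)(C)[C@H]1/C=C/C(C)=C/CS(=O)(=O)c1nnnn1-c1ccccc1
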